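Ring atoms are numbered C1 (OAc), C2 (OH), C3 (OH), C4 (oxirane CH), C5 (oxirane carbon bearing C7H2OBz), C6 (OAc). The cyclohexane is disconnected at C5–C6. One SmI2 pinacol coupling of a keto-aldehyde closes this ring and sets C5 and C6 together; it exploits the cis relationship of the C5 and C6 oxygens, which lie on the ring face opposite to the flanking C4 and C1 oxygens. The precursor is an open-chain D-gulonic acid derivative: C6 aldehyde, C5 ketone bearing CH2OPMB, C3/C4 acetonide, C2 OBOM, C1 OTES (PMB = 4-methoxybenzyl, BOM = benzyloxymethyl, TES = triethylsilyl). C4 is inverted later, when the C5 oxygen opens a C3/C4 cyclic sulfate to form the oxirane.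

Key step: step 9

Remarks on the chemistry:
- Ring carbons C1, C2, C3 and C4 are C5, C4, C3 and C2 of D-gulono-1,4-lactone. Checked centre by centre, all four are carried over unchanged; C4 alone is inverted, once, in step 16.
- Protecting groups are chosen so that every later unmasking is one selective operation. TES sits on O1 and on the primary oxygen that becomes the aldehyde. BOM sits on O2; it goes on without strong base and comes off last under neutral hydrogenolysis. PMB sits on O7; it comes off alone, so the benzoate meets no competing secondary hydroxyl.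
- Tributyl(iodomethyl)stannane (7) is assumed to be commercially available.

Step 1
Reactants: 1 D-gulono-1,4-lactone
Product: 2 2,3:5,6-di-O-isopropylidene-D-gulono-1,4-lactone
Conditions: 2,2-dimethoxypropane, p-TsOH (cat.), DMF, rt
Reagents that add atoms: 2,2-dimethoxypropane, CC(C)(OC)OC
Why: Acid-catalysed acetonide formation (transacetalisation) takes the cis-2,3-diol on the lactone ring and the terminal 5,6-diol, the two pairs that can form unstrained dioxolanes, and touches no stereocentre.

Step 2
Reactants: 2 2,3:5,6-di-O-isopropylidene-D-gulono-1,4-lactone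
Product: 3 2,3-O-isopropylidene-D-gulono-1,4-lactone
Conditions: AcOH/H2O (7:3), rt
Reagents that add atoms: none
Why: Selective acetal hydrolysis: the terminal 5,6-dioxolane should be cleaved well before the 2,3-dioxolane, which is fused to the lactone ring and deactivated by the neighbouring carbonyl group.

Step 3
Reactants: 3 2,3-O-isopropylidene-D-gulono-1,4-lactone
Product: 4 2,3-O-isopropylidene-5,6-bis-O-triethylsilyl-D-gulono-1,4-lactone
Conditions: TESCl (2.4 equiv), imidazole, DMF, 0 °C → rt
Reagents that add atoms: chlorotriethylsilane, CC[Si](Cl)(CC)CC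
Why: Silyl ether formation with TESCl/imidazole covers both hydroxyls in one operation under conditions too mild to open or epimerise the lactone.

Step 4
Reactants: 4 2,3-O-isopropylidene-5,6-bis-O-triethylsilyl-D-gulono-1,4-lactone
Product: 5 N-methoxy-N-methyl-2,3-O-isopropylidene-5,6-bis-O-triethylsilyl-D-gulonamide (4-OH free; used crude)
Conditions: MeNH(OMe)·HCl, AlMe3, CH2Cl2, 0 °C → rt; aq. potassium sodium tartrate
Reagents that add atoms: N,O-dimethylhydroxylamine hydrochloride, CNOC.Cl
Why: Weinreb amide formation by aminolysis of the lactone with the aluminium amide made from AlMe3 and the amine salt opens the ring at the acyl carbon only, so that O4 (the later O2 of the ring) is the one free hydroxyl and no stereocentre is touched.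

Step 5
Reactants: 5 N-methoxy-N-methyl-2,3-O-isopropylidene-5,6-bis-O-triethylsilyl-D-gulonamide
Product: 6 N-methoxy-N-methyl-4-O-benzyloxymethyl-2,3-O-isopropylidene-5,6-bis-O-triethylsilyl-D-gulonamide
Conditions: BOMCl, iPr2NEt, Bu4NI (cat.), CH2Cl2, 0 °C → rt
Reagents that add atoms: benzyl chloromethyl ether, ClCOCc1ccccc1
Why: Alkoxymethyl ether formation (BOM protection, SN2 on the iodomethyl ether formed in situ) needs only an amine base, so no alkoxide is formed that could relactonise onto the amide or take over the neighbouring silyl group.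

Step 6
Reactants: 7 tributyl(iodomethyl)stannane
Product: 8 tributyl[(4-methoxybenzyloxy)methyl]stannane
Conditions: 4-methoxybenzyl alcohol, NaH, THF/DMF, 0 °C; then 7, rt
Reagents that add atoms: 4-methoxybenzyl alcohol, COc1ccc(CO)cc1
Why: Williamson ether synthesis: the sodium alkoxide displaces iodide from the unhindered iodomethyl group next to tin.

Step 7
Reactants: 6 N-methoxy-N-methyl-4-O-benzyloxymethyl-2,3-O-isopropylidene-5,6-bis-O-triethylsilyl-D-gulonamide; 8 tributyl[(4-methoxybenzyloxy)methyl]stannane
Product: 10 open-chain ketone (C5 ketone bearing CH2OPMB; C3/C4 acetonide; C2 OBOM; C1 OTES; C6 as CH2OTES), via (4-methoxybenzyloxy)methyllithium 9 (not isolated)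
Conditions: 8, n-BuLi, THF, −78 °C; then 6, −78 °C; AcOH quench
Reagents that add atoms: none
Why: Tin–lithium exchange gives the α-alkoxymethyllithium 9, and its addition to the Weinreb amide stops at the chelated tetrahedral intermediate, which collapses to the ketone only on quench (Weinreb ketone synthesis), so over-addition and epimerisation at the α-carbon should not occur at −78 °C.

Step 8
Reactants: 10 open-chain ketone with C1 OTES and C6 CH2OTES
Product: 11 keto-aldehyde (C6 aldehyde; C5 ketone bearing CH2OPMB; C3/C4 acetonide; C2 OBOM; C1 OTES; used at once)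
Conditions: (COCl)2, DMSO, CH2Cl2, −78 → −40 °C; then Et3N, −78 → 0 °C
Reagents that add atoms: none
Why: Swern oxidation applied to a bis-silyl ether: the chlorosulfonium reagent cleaves the unhindered primary TES ether and oxidises it to the aldehyde in the same pot, while the secondary TES ether at C1 is too hindered to react.

Step 9
Reactants: 11 keto-aldehyde
Product: 12 cyclitol cis-5,6-diol (C1 OTES; C2 OBOM; C3/C4 acetonide; C5 OH and CH2OPMB; C6 OH)
Conditions: SmI2 (3 equiv), t-BuOH (3 equiv), THF, −78 °C → rt
Reagents that add atoms: none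
Why: Divalent samarium reduces the more easily reduced C6 aldehyde to a ketyl radical anion, which attacks the C5 ketone carbon; the resulting alkoxy radical is reduced at once and the diolate is protonated, the closest known reaction type being the SmI2 pinacol cyclisation of sugar-derived 1,6-dicarbonyl compounds to cyclitols. The cyclohexane closes in a 6-exo-trig mode. A single trivalent samarium ion bridges the ketyl oxygen and the ketone oxygen during bond formation, so the two new C–O bonds end up cis. At C6 the new C–O bond turns away from the C1 silyl ether, and at C5 it turns away from the axial C4 acetonide oxygen, which also leaves CH2OPMB equatorial in the chair-like transition state; the four centres from gulonolactone thus control both new stereocentres. The step needs chemoselectivity (aldehyde before ketone, no loss of an α-alkoxy group) and diastereoselectivity at C5 and C6; the faster reduction of the aldehyde, the absence of HMPA, the low temperature and the cis-acetonide that holds the chain ends together should secure them.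

Step 10
Reactants: 12 cyclitol cis-5,6-diol with C1 OTES
Product: 13 1,5,6-triol (C2 OBOM; C3/C4 acetonide; C7 OPMB)
Conditions: HF·pyridine, pyridine, THF, 0 °C
Reagents that add atoms: none
Why: Fluoride-mediated cleavage of the silyl ether (Si–F bond formation) frees O1 without touching the acetonide or the BOM and PMB ethers; a silyl shift between O1 and O6 in step 9 would be of no consequence, since both oxygens are freed here.

Step 11
Reactants: 13 1,5,6-triol
Product: 14 1,6-diacetate (C5 OH free; C2 OBOM; C3/C4 acetonide; C7 OPMB)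
Conditions: Ac2O, pyridine, DMAP (cat.), CH2Cl2, 0 °C → rt
Reagents that add atoms: acetic anhydride, CC(=O)OC(C)=O
Why: DMAP-catalysed esterification acetylates the two equatorial secondary hydroxyls at C1 and C6, while the axial tertiary C5 hydroxyl is too hindered to react at this temperature.

Step 12
Reactants: 14 1,6-diacetate with C7 OPMB
Product: 15 primary alcohol (C7 OH; C5 OH; C1/C6 OAc; C2 OBOM; C3/C4 acetonide)
Conditions: DDQ, CH2Cl2/pH 7 phosphate buffer (10:1), 0 °C → rt
Reagents that add atoms: none
Why: Oxidative cleavage of a PMB ether by DDQ (hydride abstraction from the electron-rich benzylic position, then hydrolysis of the oxocarbenium ion) spares the less electron-rich BOM ether, and the buffered water should intercept the cation before the C5 hydroxyl can close an acetal.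

Step 13
Reactants: 15 primary alcohol
Product: 16 C7 benzoate (C5 OH; C1/C6 OAc; C2 OBOM; C3/C4 acetonide)
Conditions: BzCl, pyridine, CH2Cl2, 0 °C
Reagents that add atoms: benzoyl chloride, O=C(Cl)c1ccccc1
Why: Acylation of the only primary hydroxyl with an acid chloride (esterification); the tertiary C5 hydroxyl does not compete.

Step 14
Reactants: 16 C7 benzoate with C3/C4 acetonide
Product: 17 3,4,5-triol (C1/C6 OAc; C2 OBOM; C7 OBz)
Conditions: AcOH/H2O (4:1), 50 °C
Reagents that add atoms: none
Why: Acid-catalysed acetal hydrolysis removes the isopropylidene group in aqueous acetic acid, a medium that the esters and the less labile formaldehyde acetal of the BOM group should tolerate.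

Step 15
Reactants: 17 3,4,5-triol
Product: 19 3,4-cyclic sulfate (C5 OH free; C1/C6 OAc; C2 OBOM; C7 OBz), via 3,4-cyclic sulfite 18 (not isolated)
Conditions: SOCl2, Et3N, CH2Cl2, 0 °C; then RuCl3·xH2O (cat.), NaIO4, MeCN/H2O, 0 °C
Reagents that add atoms: thionyl chloride, O=S(Cl)Cl; sodium periodate, [Na+].[O-]I(=O)(=O)=O
Why: Cyclic sulfate synthesis from a 1,2-diol (cyclic sulfite with SOCl2, then RuO4-catalysed oxidation at sulfur): the five-membered ring closes across the cis C3/C4 pair, and the hindered tertiary C5 hydroxyl stays free.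

Step 16
Reactants: 19 3,4-cyclic sulfate
Product: 21 4,5-epoxy-3-ol (C1/C6 OAc; C2 OBOM; C7 OBz), via epoxy sulfate DBU-H salt 20 (not isolated)
Conditions: DBU, THF, 0 °C → rt; then H2SO4 (cat.), H2O (2 equiv), THF, rt
Reagents that add atoms: none
Why: Intramolecular SN2 opening of the cyclic sulfate (epoxide formation, 3-exo-tet) by the C5 oxygen, which stands trans-diaxial to the C4–O bond, inverts C4 and places the oxirane on the face of the C6 acetate, and acid hydrolysis of the sulfate monoester with S–O cleavage then frees the C3 hydroxyl with retention.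

Step 17
Reactants: 21 4,5-epoxy-3-ol with C2 OBOM
Product: 22 target compound CNP0171674.1
Conditions: H2 (1 atm), Pd/C, EtOAc, rt
Reagents that add atoms: none
Why: Catalytic hydrogenolysis cleaves the benzylic C–O bond of the BOM group and the hemiformal left behind loses formaldehyde, all under neutral conditions in which the oxirane and the three esters should neither react nor migrate.

Compound list
1 | D-gulono-1,4-lactone | O=C1[C@H](O)[C@H](O)[C@@H](O1)[C@H](O)CO | starting material
2 | 2,3:5,6-di-O-isopropylidene-D-gulono-1,4-lactone | O=C1[C@H](OC(C)(C)O2)[C@H]2[C@@H](O1)[C@H]3COC(C)(C)O3 | intermediate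
3 | 2,3-O-isopropylidene-D-gulono-1,4-lactone | O=C1[C@H](OC(C)(C)O2)[C@H]2[C@@H](O1)[C@H](O)CO | intermediate
4 | 2,3-O-isopropylidene-5,6-bis-O-triethylsilyl-D-gulono-1,4-lactone | O=C1[C@H](OC(C)(C)O2)[C@H]2[C@@H](O1)[C@H](O[Si](CC)(CC)CC)CO[Si](CC)(CC)CC | intermediate
5 | N-methoxy-N-methyl-2,3-O-isopropylidene-5,6-bis-O-triethylsilyl-D-gulonamide (4-OH free) | CON(C)C(=O)[C@H](OC(C)(C)O1)[C@H]1[C@@H](O)[C@H](O[Si](CC)(CC)CC)CO[Si](CC)(CC)CC | intermediate
6 | N-methoxy-N-methyl-4-O-benzyloxymethyl-2,3-O-isopropylidene-5,6-bis-O-triethylsilyl-D-gulonamide | CON(C)C(=O)[C@H](OC(C)(C)O1)[C@H]1[C@@H](OCOCc1ccccc1)[C@H](O[Si](CC)(CC)CC)CO[Si](CC)(CC)CC | intermediate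
7 | tributyl(iodomethyl)stannane | CCCC[Sn](CCCC)(CCCC)CI | starting material
8 | tributyl[(4-methoxybenzyloxy)methyl]stannane | CCCC[Sn](CCCC)(CCCC)COCc1ccc(OC)cc1 | intermediate
9 | (4-methoxybenzyloxy)methyllithium (not isolated) | [Li]COCc1ccc(OC)cc1 | intermediate
10 | open-chain ketone: C5 ketone bearing CH2OPMB, C3/C4 acetonide, C2 OBOM, C1 OTES, C6 CH2OTES (D-gulo centres retained) | COc1ccc(COCC(=O)[C@H](OC(C)(C)O2)[C@H]2[C@@H](OCOCc2ccccc2)[C@H](O[Si](CC)(CC)CC)CO[Si](CC)(CC)CC)cc1 | intermediate
11 | keto-aldehyde: C6 aldehyde, C5 ketone bearing CH2OPMB, C3/C4 acetonide, C2 OBOM, C1 OTES | COc1ccc(COCC(=O)[C@H](OC(C)(C)O2)[C@H]2[C@@H](OCOCc2ccccc2)[C@H](O[Si](CC)(CC)CC)C=O)cc1 | intermediate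
12 | cyclitol cis-5,6-diol: C1 OTES, C2 OBOM, C3/C4 acetonide, C5 OH and CH2OPMB, C6 OH (O1, O3, O4 and C7 on one face; O2, O5, O6 on the other) | CC[Si](CC)(CC)O[C@H]1[C@H](OCOCc2ccccc2)[C@H]3OC(C)(C)O[C@H]3[C@@](O)(COCc4ccc(OC)cc4)[C@@H]1O | intermediate
13 | 1,5,6-triol: C2 OBOM, C3/C4 acetonide, C7 OPMB | O[C@H]1[C@H](OCOCc2ccccc2)[C@H]3OC(C)(C)O[C@H]3[C@@](O)(COCc4ccc(OC)cc4)[C@@H]1O | intermediate
14 | 1,6-diacetate: C5 OH, C2 OBOM, C3/C4 acetonide, C7 OPMB | CC(=O)O[C@H]1[C@H](OCOCc2ccccc2)[C@H]3OC(C)(C)O[C@H]3[C@@](O)(COCc4ccc(OC)cc4)[C@@H]1OC(C)=O | intermediate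
15 | primary alcohol: C7 OH, C5 OH, C1/C6 OAc, C2 OBOM, C3/C4 acetonide | CC(=O)O[C@H]1[C@H](OCOCc2ccccc2)[C@H]3OC(C)(C)O[C@H]3[C@@](O)(CO)[C@@H]1OC(C)=O | intermediate
16 | C7 benzoate: C5 OH, C1/C6 OAc, C2 OBOM, C3/C4 acetonide | CC(=O)O[C@H]1[C@H](OCOCc2ccccc2)[C@H]3OC(C)(C)O[C@H]3[C@@](O)(COC(=O)c4ccccc4)[C@@H]1OC(C)=O | intermediate
17 | 3,4,5-triol: C1/C6 OAc, C2 OBOM, C7 OBz | CC(=O)O[C@H]1[C@H](OCOCc2ccccc2)[C@@H](O)[C@@H](O)[C@@](O)(COC(=O)c3ccccc3)[C@@H]1OC(C)=O | intermediate
18 | 3,4-cyclic sulfite of 17 (either configuration at sulfur; not isolated) | CC(=O)O[C@H]1[C@H](OCOCc2ccccc2)[C@H]3OS(=O)O[C@H]3[C@@](O)(COC(=O)c4ccccc4)[C@@H]1OC(C)=O | intermediate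
19 | 3,4-cyclic sulfate of 17 (C5 OH free) | CC(=O)O[C@H]1[C@H](OCOCc2ccccc2)[C@H]3OS(=O)(=O)O[C@H]3[C@@](O)(COC(=O)c4ccccc4)[C@@H]1OC(C)=O | intermediate
20 | 4,5-epoxide 3-sulfate, DBU-H salt (not isolated) | CC(=O)O[C@H]1[C@H](OCOCc2ccccc2)[C@@H](OS(=O)(=O)[O-])[C@@H]3O[C@]3(COC(=O)c4ccccc4)[C@@H]1OC(C)=O.C1CCC2=[NH+]CCCN2CC1 | intermediate
21 | 4,5-epoxy-3-ol: C1/C6 OAc, C2 OBOM, C7 OBz | CC(=O)O[C@H]1[C@H](OCOCc2ccccc2)[C@@H](O)[C@@H]3O[C@]3(COC(=O)c4ccccc4)[C@@H]1OC(C)=O | intermediate
22 | CNP0171674.1 | CC(=O)O[C@H]1[C@H](O)[C@@H](O)[C@@H]2O[C@]2(COC(=O)c2ccccc2)[C@@H]1OC(C)=O | target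

Total step count: 17. Longest linear sequence: 16 steps (steps 1–5 and 7–17, from D-gulono-1,4-lactone); step 6 prepares stannane 8 in a side branch.

Steps most likely to fail

1. Step 9 (key step). What may go wrong: electron transfer to the α,α'-dialkoxy ketone with expulsion of an α-alkoxy group, simple reduction of the aldehyde, or poor facial selectivity at C5 and C6 if the coupling does not pass through the samarium-bridged arrangement. The fallback sets out from keto-aldehyde 11 and comes back at diol 12. Both carbonyl groups of 11 would be methylenated by a double Wittig reaction (Ph3P=CH2, THF, −78 °C → rt) to give the 1,7-diene F1. Ring-closing metathesis with the second-generation Grubbs catalyst (CH2Cl2, 40 °C) would then form the same C5–C6 bond as an alkene, the cyclohexene F2. Dihydroxylation with OsO4 (cat.) and NMO in acetone/H2O should take place on the face opposite to the two allylic oxygens at C1 and C4, which is the face that 12 requires.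

2. Step 16. What may go wrong: acyl transfer from O6 or O7 to the C5 alkoxide in competition with ring closure, or opening of the new oxirane by acid while the sulfate monoester is hydrolysed. The fallback sets out from triol 17 and comes back at epoxy alcohol 21, so it bypasses steps 15 and 16. A Mitsunobu cyclodehydration (PPh3, DIAD, toluene, 0 → 80 °C) would take up the cis C3/C4 diol as a dioxaphosphorane. This can open productively only as the C4 oxyphosphonium ion, because C4 alone has a trans-vicinal hydroxyl. Displacement by O5 with inversion at C4 should give 21 directly, leaving O3 free; this fallback makes no new compound (F0).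

3. Step 5. What may go wrong: relactonisation of the γ-hydroxy Weinreb amide with loss of the amine, or silyl transfer from O5 to O4, before the BOM ether is in place. The fallback sets out from lactone 4 and comes back at ketone 10. Lactone 4 would be opened with morpholine (THF, rt → 40 °C) to the hydroxy morpholine amide F3, which carries a much poorer leaving group and should resist ring closure. BOM protection as in step 5 would give the protected morpholine amide F4. Addition of organolithium 9 (from 8 and n-BuLi, THF, −78 °C), followed by AcOH quench, should then give ketone 10 by acyl substitution on the morpholine amide.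

Further compounds
F1 | step 9 | 1,7-diene: both carbonyl groups of 11 replaced by C=CH2 (C1 OTES, C2 OBOM, C3/C4 acetonide, CH2OPMB on the 1,1-disubstituted alkene) | COc1ccc(COCC(=C)[C@H](OC(C)(C)O2)[C@H]2[C@@H](OCOCc2ccccc2)[C@H](O[Si](CC)(CC)CC)C=C)cc1
F2 | step 9 | cyclohexene with C5=C6 double bond: C1 OTES, C2 OBOM, C3/C4 acetonide, C5 CH2OPMB | CC[Si](CC)(CC)O[C@H]1[C@H](OCOCc2ccccc2)[C@H]3OC(C)(C)O[C@H]3C(COCc4ccc(OC)cc4)=C1
F0 | step 16 | none | none
F3 | step 5 | 4-(2,3-O-isopropylidene-5,6-bis-O-triethylsilyl-D-gulonoyl)morpholine (4-OH free) | O=C(N1CCOCC1)[C@H](OC(C)(C)O2)[C@H]2[C@@H](O)[C@H](O[Si](CC)(CC)CC)CO[Si](CC)(CC)CC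
F4 | step 5 | 4-(4-O-benzyloxymethyl-2,3-O-isopropylidene-5,6-bis-O-triethylsilyl-D-gulonoyl)morpholine | O=C(N1CCOCC1)[C@H](OC(C)(C)O2)[C@H]2[C@@H](OCOCc2ccccc2)[C@H](O[Si](CC)(CC)CC)CO[Si](CC)(CC)CC
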